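**Retrosynthetic overview**
1. Target 27 ⇐ hydroxy acid 26 ⇐ side-chain diene by two Wittig reactions on the C12 aldehyde; 7α-OH by SeO2 allylic hydroxylation of the 8(17)-alkene; C17 by Wittig methylenation of C8 ketone 20; C11–C12 is the hydroborated C9 vinyl group.
2. The trans ring fusion (5α-H) comes from radical (hydrogen-atom-transfer) hydrogenation of the C5=C6 alkene in octalin 16.
3. Ring A is closed by the C2–C3 bond: a sulfonyl carbanion on C2 adds 6-endo to C3 of a 2-(cyclohexenyl)acrylate, and the resulting dienolate takes up the C18 methyl at C4 in the same flask (12 → 15). The enabling feature is that C4 of ring A is quaternary and bears the C19 carboxyl: as the sp2 carbon of C3=C4(C19O2R)–C5=C6 it makes C3 an acceptor and then C4 a nucleophile, while the axial C20 methyl on the ring-fusion carbon C10 steers the methyl to the α face.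
4. Monocycle 12 ⇐ enol triflate 7 + stannyl acrylate 11 (Stille); 7 ⇐ quinone monoketal 1 by Rh-catalysed desymmetrising vinyl addition (C9), α'-methylation and Michael addition to phenyl vinyl sulfone (C10, C1–C2), then reductive triflation.
5. Ring order: ring B is the six-membered ring of 1 from the start; ring A is formed in step 8.

Key step: step 8

Remark: atoms carry the labdane numbering of the target (C1–C10 ring carbons, C11–C16 side chain, C17 exocyclic methylene carbon, C18 methyl on C4, C19 carboxyl carbon, C20 methyl on C10), α is the face opposite to C20, the target is read as 7α-acetoxylabda-8(17),12E,14-trien-19-oic acid, and quinone monoketal 1 is taken as a catalogue compound.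

Step 1
Reactants: 1 4,4-dimethoxycyclohexa-2,5-dien-1-one
Product: 2 (S)-4,4-dimethoxy-5-vinylcyclohex-2-en-1-one
Conditions: potassium vinyltrifluoroborate (1.1 equiv), [Rh(cod)2]PF6 (3 mol %), (S)-BINAP (3.3 mol %), Et3N, toluene/H2O 10:1, 90 °C
Reagents that add atoms: potassium vinyltrifluoroborate, C=C[B-](F)(F)F.[K+]
Why: Rh-catalysed asymmetric 1,4-addition (Hayashi–Miyaura type) to one of the two homotopic enone halves; (S)-BINAP is chosen by analogy with cyclohexenone, where it directs the organorhodium to the face that corresponds to (S)-2, and this sets C9 (the later 9β side chain), while the limited amount of vinyl donor should spare the second enone.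

Step 2
Reactants: 2 (S)-4,4-dimethoxy-5-vinylcyclohex-2-en-1-one
Product: 4 (5R)-4,4-dimethoxy-6-methyl-5-vinylcyclohex-2-en-1-one (both C6 epimers), via lithium dienolate 3 (not isolated)
Conditions: LiN(i-Pr)2, THF, −78 °C; then MeI, −78 to −20 °C
Reagents that add atoms: iodomethane, CI
Why: Kinetic α'-alkylation of an enone enolate, regiospecific because C10 is the only enolisable carbon (C6 is sp2, C8 is quaternary); the C10 configuration does not matter since this centre is re-enolised in step 3.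

Step 3
Reactants: 4 (5R)-4,4-dimethoxy-6-methyl-5-vinylcyclohex-2-en-1-one
Product: 5 (5R,6R)-4,4-dimethoxy-6-methyl-6-[2-(phenylsulfonyl)ethyl]-5-vinylcyclohex-2-en-1-one
Conditions: phenyl vinyl sulfone, KOt-Bu (0.2 equiv), t-BuOH/THF, 0 °C to rt
Reagents that add atoms: phenyl vinyl sulfone, C=CS(=O)(=O)c1ccccc1
Why: Base-catalysed Michael addition of the tetrasubstituted enolate to the vinyl sulfone; the acceptor should approach anti to the neighbouring C9 vinyl group, which creates the quaternary C10 with C20 cis to the vinyl group, and the protic medium protonates the α-sulfonyl carbanion before it can add to the ring enone.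

Step 4
Reactants: 5 (5R,6R)-4,4-dimethoxy-6-methyl-6-[2-(phenylsulfonyl)ethyl]-5-vinylcyclohex-2-en-1-one
Product: 7 (5R,6R)-4,4-dimethoxy-6-methyl-6-[2-(phenylsulfonyl)ethyl]-5-vinylcyclohex-1-en-1-yl trifluoromethanesulfonate, via lithium enolate 6 (not isolated)
Conditions: LiBH(s-Bu)3, THF, −78 °C; then PhNTf2, −78 °C to rt
Reagents that add atoms: N-phenylbis(trifluoromethanesulfonimide), O=S(=O)(N(c1ccccc1)S(=O)(=O)C(F)(F)F)C(F)(F)F
Why: Reductive triflation: conjugate hydride addition (1,2-attack is blocked by the quaternary C10) gives the C5–C6 enolate regiospecifically and this is trapped on oxygen; no stereocentre is formed.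

Step 5
Reactants: 8 propiolic acid; 9 2-(trimethylsilyl)ethanol
Product: 10 2-(trimethylsilyl)ethyl propiolate
Conditions: DCC, DMAP (cat.), CH2Cl2, −20 to 0 °C
Reagents that add atoms: none
Why: Steglich esterification installs the fluoride-labile ester that will later release the hindered C19 acid without attack at its carbonyl.

Step 6
Reactants: 10 2-(trimethylsilyl)ethyl propiolate
Product: 11 2-(trimethylsilyl)ethyl 2-(tributylstannyl)acrylate
Conditions: Bu3SnH, Pd(PPh3)4 (2 mol %), THF, 0 °C to rt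
Reagents that add atoms: tributyltin hydride, CCCC[SnH](CCCC)CCCC
Why: Pd-catalysed syn hydrostannation of an alkynoate, which places tin on the α-carbon and so gives the 1,1-disubstituted vinylstannane.

Step 7
Reactants: 7 (5R,6R)-4,4-dimethoxy-6-methyl-6-[2-(phenylsulfonyl)ethyl]-5-vinylcyclohex-1-en-1-yl trifluoromethanesulfonate; 11 2-(trimethylsilyl)ethyl 2-(tributylstannyl)acrylate
Product: 12 2-(trimethylsilyl)ethyl 2-[(5R,6R)-4,4-dimethoxy-6-methyl-6-[2-(phenylsulfonyl)ethyl]-5-vinylcyclohex-1-en-1-yl]acrylate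
Conditions: Pd(PPh3)4 (10 mol %), CuCl, LiCl, DMSO, 60 °C
Reagents that add atoms: none
Why: Copper-accelerated Stille coupling of the hindered enol triflate with the α-stannyl acrylate joins C5 to C4 and delivers the 2-(cyclohexenyl)acrylate; no stereocentre is touched.

Step 8
Reactants: 12 2-(trimethylsilyl)ethyl 2-[(5R,6R)-4,4-dimethoxy-6-methyl-6-[2-(phenylsulfonyl)ethyl]-5-vinylcyclohex-1-en-1-yl]acrylate
Product: 15 2-(trimethylsilyl)ethyl 8,8-dimethoxy-2ξ-(phenylsulfonyl)-13,14,15,16,17-pentanorlabda-5,11-dien-19-oate, via lithiated sulfone 13 (not isolated), via lithium dienolate 14 (not isolated)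
Conditions: LiN(i-Pr)2 (1.05 equiv), THF/DMPU, −78 to −30 °C; then MeI, −78 to 0 °C
Reagents that add atoms: iodomethane, CI
Why: The base removes the most acidic C–H (α to the sulfone at C2; no ketone is present) and the soft carbanion 13 adds to the unsubstituted acrylate terminus C3 (anionic Michael addition), which closes ring A in the 6-endo-trig mode and gives the cross-conjugated lithium dienolate 14. MeI then alkylates 14 at its α-carbon C4 (deconjugative α-alkylation of an ester dienolate), so that the C5=C6 double bond is kept for step 11. The closest known reaction types are Michael-initiated ring closures of sulfone carbanions onto enoates with in situ enolate alkylation, and the deconjugative methylation of octalin-4-carboxylate dienolates. The new quaternary stereocentre C4 is controlled by the C20 methyl on C10, which is syn-axial to the β face of C4, so MeI should enter from the α (equatorial) face and leave the ester axial (β); the C2 centre forms as a mixture and is erased in step 9. The step needs 1,4- over 1,2-addition, α- over γ-alkylation and α-face methylation; these should be secured by the unhindered CH2 acceptor with a soft nucleophile in DMPU, by the lithium ester dienolate, and by the axial C20 methyl.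

Step 9
Reactants: 15 2-(trimethylsilyl)ethyl 8,8-dimethoxy-2ξ-(phenylsulfonyl)-13,14,15,16,17-pentanorlabda-5,11-dien-19-oate
Product: 16 2-(trimethylsilyl)ethyl 8,8-dimethoxy-13,14,15,16,17-pentanorlabda-5,11-dien-19-oate
Conditions: Na(Hg) (6% Na), Na2HPO4, MeOH/THF, −20 to 0 °C
Reagents that add atoms: none
Why: Reductive desulfonylation by electron transfer removes the activating group and with it the stereorandom C2 centre, so both epimers of 15 should give one compound.

Step 10
Reactants: 16 2-(trimethylsilyl)ethyl 8,8-dimethoxy-13,14,15,16,17-pentanorlabda-5,11-dien-19-oate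
Product: 18 2-(trimethylsilyl)ethyl 12-hydroxy-8,8-dimethoxy-13,14,15,16,17-pentanorlabd-5-en-19-oate, via B-alkyl-9-BBN 17 (not isolated)
Conditions: 9-BBN, THF, 0 °C to rt; then NaOH, H2O2, 0 °C
Reagents that add atoms: 9-borabicyclo[3.3.1]nonane (boron of 17), B1C2CCCC1CCC2; hydrogen peroxide, OO
Why: Anti-Markovnikov hydroboration–oxidation, in which 9-BBN should select the monosubstituted C11=C12 alkene over the trisubstituted C5=C6 alkene flanked by two quaternary carbons; no stereocentre is formed.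

Step 11
Reactants: 18 2-(trimethylsilyl)ethyl 12-hydroxy-8,8-dimethoxy-13,14,15,16,17-pentanorlabd-5-en-19-oate
Product: 19 2-(trimethylsilyl)ethyl 12-hydroxy-8,8-dimethoxy-13,14,15,16,17-pentanorlabdan-19-oate
Conditions: Mn(dpm)3 (10 mol %), PhSiH3, t-BuOOH, i-PrOH, rt
Reagents that add atoms: none
Why: Radical hydrogenation by hydrogen atom transfer (Mukaiyama-type): H adds to C6, and the tertiary C5 radical should take its hydrogen on the α face, away from the axial C20 methyl and the axial C19 ester, which gives the thermodynamically preferred trans-decalin (5α-H).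

Step 12
Reactants: 19 2-(trimethylsilyl)ethyl 12-hydroxy-8,8-dimethoxy-13,14,15,16,17-pentanorlabdan-19-oate
Product: 20 2-(trimethylsilyl)ethyl 12-hydroxy-8-oxo-13,14,15,16,17-pentanorlabdan-19-oate
Conditions: PPTS, acetone/H2O, 50 °C
Reagents that add atoms: water, O
Why: Acid-catalysed ketal hydrolysis frees the C8 ketone; the C9 side chain, now α to the carbonyl, is equatorial (β) and therefore configurationally safe.

Step 13
Reactants: 20 2-(trimethylsilyl)ethyl 12-hydroxy-8-oxo-13,14,15,16,17-pentanorlabdan-19-oate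
Product: 21 2-(trimethylsilyl)ethyl 12-hydroxy-13,14,15,16-tetranorlabd-8(17)-en-19-oate
Conditions: Ph3PCH3Br, KOt-Bu (excess), toluene, 80 °C
Reagents that add atoms: methyltriphenylphosphonium bromide, C[P+](c1ccccc1)(c1ccccc1)c1ccccc1.[Br-]
Why: Wittig methylenation of the hindered C8 ketone with the hydroxyl carried as its alkoxide; any C9 epimerisation under base should converge on the equatorial side chain already present.

Step 14
Reactants: 21 2-(trimethylsilyl)ethyl 12-hydroxy-13,14,15,16-tetranorlabd-8(17)-en-19-oate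
Product: 22 2-(trimethylsilyl)ethyl 7α,12-dihydroxy-13,14,15,16-tetranorlabd-8(17)-en-19-oate
Conditions: SeO2 (0.3 equiv), t-BuOOH, CH2Cl2, 0 °C to rt
Reagents that add atoms: tert-butyl hydroperoxide, CC(C)(C)OO; selenium dioxide, O=[Se]=O
Why: SeO2 allylic hydroxylation (ene reaction, then [2,3]-sigmatropic shift) at the ring CH2 (C7) in preference to the hindered methine C9; the axial 7α-H is removed and oxygen is returned to the same α face, opposite to C20, which should give the axial 7α-alcohol.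

Step 15
Reactants: 22 2-(trimethylsilyl)ethyl 7α,12-dihydroxy-13,14,15,16-tetranorlabd-8(17)-en-19-oate
Product: 24 2-(trimethylsilyl)ethyl (12E)-7α-hydroxy-14-oxo-15-norlabda-8(17),12-dien-19-oate, via aldehyde 23 (not isolated)
Conditions: TEMPO (10 mol %), PhI(OAc)2, CH2Cl2, rt; then Ph3P=C(Me)CHO, toluene, 80 °C
Reagents that add atoms: 2-(triphenylphosphoranylidene)propanal, CC(C=O)=P(c1ccccc1)(c1ccccc1)c1ccccc1
Why: Oxoammonium (TEMPO) oxidation should select the primary C12 alcohol over the hindered axial C7 alcohol, and the stabilised ylide then gives the trisubstituted enal in a one-pot Wittig reaction, with the E geometry set by the stabilised ylide.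

Step 16
Reactants: 24 2-(trimethylsilyl)ethyl (12E)-7α-hydroxy-14-oxo-15-norlabda-8(17),12-dien-19-oate
Product: 25 2-(trimethylsilyl)ethyl 7α-hydroxylabda-8(17),12E,14-trien-19-oate
Conditions: Ph3PCH3Br, KN(SiMe3)2 (excess), THF, −78 to 0 °C
Reagents that add atoms: methyltriphenylphosphonium bromide, C[P+](c1ccccc1)(c1ccccc1)c1ccccc1.[Br-]
Why: Wittig methylenation of the enal carbonyl completes the diene without touching the C12=C13 geometry.

Step 17
Reactants: 25 2-(trimethylsilyl)ethyl 7α-hydroxylabda-8(17),12E,14-trien-19-oate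
Product: 26 7α-hydroxylabda-8(17),12E,14-trien-19-oic acid
Conditions: Bu4NF, THF, 0 °C to rt; then 0.5 M HCl
Reagents that add atoms: none
Why: Fluoride attacks silicon and the 2-silylethyl ester fragments to ethylene and the carboxylate, a cleavage that does not depend on access to the shielded axial C19 carbonyl.

Step 18
Reactants: 26 7α-hydroxylabda-8(17),12E,14-trien-19-oic acid
Product: 27 7α-acetoxylabda-8(17),12E,14-trien-19-oic acid
Conditions: Ac2O, pyridine, DMAP (cat.), CH2Cl2, rt; then H2O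
Reagents that add atoms: acetic anhydride, CC(=O)OC(C)=O
Why: DMAP-catalysed O-acetylation of the 7α-alcohol with retention; any mixed anhydride formed at the hindered acid is hydrolysed in the aqueous work-up.

**Compound list**
1 | 4,4-dimethoxycyclohexa-2,5-dien-1-one | COC1(OC)C=CC(=O)C=C1 | starting material
2 | (S)-4,4-dimethoxy-5-vinylcyclohex-2-en-1-one | O=C1C=CC(OC)(OC)[C@H](C=C)C1 | intermediate
3 | lithium dienolate of 2 | [Li+].[O-]C1=C[C@@H](C=C)C(OC)(OC)C=C1 | intermediate
4 | (5R)-4,4-dimethoxy-6-methyl-5-vinylcyclohex-2-en-1-one (both C6 epimers) | O=C1C=CC(OC)(OC)[C@H](C=C)C1C | intermediate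
5 | (5R,6R)-4,4-dimethoxy-6-methyl-6-[2-(phenylsulfonyl)ethyl]-5-vinylcyclohex-2-en-1-one | O=C1C=CC(OC)(OC)[C@H](C=C)[C@@]1(C)CCS(=O)(=O)c2ccccc2 | intermediate
6 | lithium enolate from 1,4-hydride addition to 5 | [Li+].[O-]C1=CCC(OC)(OC)[C@H](C=C)[C@@]1(C)CCS(=O)(=O)c2ccccc2 | intermediate
7 | (5R,6R)-4,4-dimethoxy-6-methyl-6-[2-(phenylsulfonyl)ethyl]-5-vinylcyclohex-1-en-1-yl trifluoromethanesulfonate | O=S(=O)(OC1=CCC(OC)(OC)[C@H](C=C)[C@@]1(C)CCS(=O)(=O)c2ccccc2)C(F)(F)F | intermediate
8 | propiolic acid | C#CC(=O)O | starting material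
9 | 2-(trimethylsilyl)ethanol | C[Si](C)(C)CCO | starting material
10 | 2-(trimethylsilyl)ethyl propiolate | C#CC(=O)OCC[Si](C)(C)C | intermediate
11 | 2-(trimethylsilyl)ethyl 2-(tributylstannyl)acrylate | C=C(C(=O)OCC[Si](C)(C)C)[Sn](CCCC)(CCCC)CCCC | intermediate
12 | 2-(trimethylsilyl)ethyl 2-[(5R,6R)-4,4-dimethoxy-6-methyl-6-[2-(phenylsulfonyl)ethyl]-5-vinylcyclohex-1-en-1-yl]acrylate | C=C(C(=O)OCC[Si](C)(C)C)C1=CCC(OC)(OC)[C@H](C=C)[C@@]1(C)CCS(=O)(=O)c2ccccc2 | intermediate
13 | lithiated sulfone of 12 (carbanion at C2) | [Li+].C=C(C(=O)OCC[Si](C)(C)C)C1=CCC(OC)(OC)[C@H](C=C)[C@@]1(C)C[CH-]S(=O)(=O)c2ccccc2 | intermediate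
14 | lithium dienolate after ring closure (C19 enolate, C5=C6 alkene, sulfone on C2) | [Li+].[O-]C(OCC[Si](C)(C)C)=C1CC(S(=O)(=O)c2ccccc2)C[C@]3(C)[C@@H](C=C)C(OC)(OC)CC=C13 | intermediate
15 | 2-(trimethylsilyl)ethyl 8,8-dimethoxy-2ξ-(phenylsulfonyl)-13,14,15,16,17-pentanorlabda-5,11-dien-19-oate | C=C[C@H]1C(OC)(OC)CC=C2[C@]1(C)CC(S(=O)(=O)c3ccccc3)C[C@]2(C)C(=O)OCC[Si](C)(C)C | intermediate
16 | 2-(trimethylsilyl)ethyl 8,8-dimethoxy-13,14,15,16,17-pentanorlabda-5,11-dien-19-oate | C=C[C@H]1C(OC)(OC)CC=C2[C@]1(C)CCC[C@]2(C)C(=O)OCC[Si](C)(C)C | intermediate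
17 | B-alkyl-9-BBN adduct of 16 (boron on C12) | C(C[C@H]1C(OC)(OC)CC=C2[C@]1(C)CCC[C@]2(C)C(=O)OCC[Si](C)(C)C)B3C4CCCC3CCC4 | intermediate
18 | 2-(trimethylsilyl)ethyl 12-hydroxy-8,8-dimethoxy-13,14,15,16,17-pentanorlabd-5-en-19-oate | OCC[C@H]1C(OC)(OC)CC=C2[C@]1(C)CCC[C@]2(C)C(=O)OCC[Si](C)(C)C | intermediate
19 | 2-(trimethylsilyl)ethyl 12-hydroxy-8,8-dimethoxy-13,14,15,16,17-pentanorlabdan-19-oate | OCC[C@H]1C(OC)(OC)CC[C@@H]2[C@]1(C)CCC[C@]2(C)C(=O)OCC[Si](C)(C)C | intermediate
20 | 2-(trimethylsilyl)ethyl 12-hydroxy-8-oxo-13,14,15,16,17-pentanorlabdan-19-oate | OCC[C@H]1C(=O)CC[C@@H]2[C@]1(C)CCC[C@]2(C)C(=O)OCC[Si](C)(C)C | intermediate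
21 | 2-(trimethylsilyl)ethyl 12-hydroxy-13,14,15,16-tetranorlabd-8(17)-en-19-oate | OCC[C@H]1C(=C)CC[C@@H]2[C@]1(C)CCC[C@]2(C)C(=O)OCC[Si](C)(C)C | intermediate
22 | 2-(trimethylsilyl)ethyl 7α,12-dihydroxy-13,14,15,16-tetranorlabd-8(17)-en-19-oate | OCC[C@H]1C(=C)[C@H](O)C[C@@H]2[C@]1(C)CCC[C@]2(C)C(=O)OCC[Si](C)(C)C | intermediate
23 | 2-(trimethylsilyl)ethyl 7α-hydroxy-12-oxo-13,14,15,16-tetranorlabd-8(17)-en-19-oate | O=CC[C@H]1C(=C)[C@H](O)C[C@@H]2[C@]1(C)CCC[C@]2(C)C(=O)OCC[Si](C)(C)C | intermediate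
24 | 2-(trimethylsilyl)ethyl (12E)-7α-hydroxy-14-oxo-15-norlabda-8(17),12-dien-19-oate | O=C/C(C)=C/C[C@H]1C(=C)[C@H](O)C[C@@H]2[C@]1(C)CCC[C@]2(C)C(=O)OCC[Si](C)(C)C | intermediate
25 | 2-(trimethylsilyl)ethyl 7α-hydroxylabda-8(17),12E,14-trien-19-oate | C=C/C(C)=C/C[C@H]1C(=C)[C@H](O)C[C@@H]2[C@]1(C)CCC[C@]2(C)C(=O)OCC[Si](C)(C)C | intermediate
26 | 7α-hydroxylabda-8(17),12E,14-trien-19-oic acid | C=C/C(C)=C/C[C@H]1C(=C)[C@H](O)C[C@@H]2[C@]1(C)CCC[C@]2(C)C(=O)O | intermediate
27 | 7α-acetoxylabda-8(17),12E,14-trien-19-oic acid (CNP0135450.1) | C=C/C(C)=C/C[C@H]1C(=C)[C@H](OC(C)=O)C[C@@H]2[C@]1(C)CCC[C@]2(C)C(=O)O | target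

**Step count and risks**
Total step count: 18. Longest linear sequence: 16 steps (steps 1–4 and 7–18, from 1); steps 5 and 6 make the coupling partner 11.

Most likely to fail:

1. Step 8. What may go wrong: attack of the carbanion on the ester carbonyl instead of conjugate addition, or unselective capture of the hindered dienolate by MeI (O- or γ-alkylation, attack on the wrong face). The fallback sets out from 12 and comes back at 19. Ring closure is separated from the control of C4 and C5, which is moved to dissolving-metal chemistry. 12 would be cyclised with catalytic KOt-Bu in t-BuOH/THF (reversible Michael addition with proton quench) and the double-bond isomers equilibrated with DBU to the conjugated tetrasubstituted ester, 2-(trimethylsilyl)ethyl 8,8-dimethoxy-2ξ-(phenylsulfonyl)-13,14,15,16,17,18-hexanorlabda-4,11-dien-19-oate F1. Birch-type reductive methylation (Li, NH3/THF, t-BuOH 1 equiv, −78 °C; then MeI) should protonate C5 axially (trans fusion), methylate the ester enolate from the α face and cleave the sulfone in the same flask, giving 2-(trimethylsilyl)ethyl 8,8-dimethoxy-13,14,15,16,17-pentanorlabd-11-en-19-oate F2. Hydroboration–oxidation as in step 10 then gives 19, so steps 9 and 11 fall away.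

2. Step 11. What may go wrong: no hydrogen atom transfer to the alkene shielded by two quaternary carbons, or delivery of the second hydrogen to the β face. The fallback sets out from 16 and comes back at 22. The C5=C6 bond is used instead to bring in the C7 oxygen, and C5–H is set by dissolving-metal reduction. Allylic oxidation (CrO3, 3,5-dimethylpyrazole, CH2Cl2, −20 °C) would give the enone 2-(trimethylsilyl)ethyl 8,8-dimethoxy-7-oxo-13,14,15,16,17-pentanorlabda-5,11-dien-19-oate F3. Li/NH3 would give the trans-fused ketone 2-(trimethylsilyl)ethyl 8,8-dimethoxy-7-oxo-13,14,15,16,17-pentanorlabd-11-en-19-oate F4. LiBH(s-Bu)3 should attack equatorially to give the axial alcohol 2-(trimethylsilyl)ethyl 7α-hydroxy-8,8-dimethoxy-13,14,15,16,17-pentanorlabd-11-en-19-oate F5. 9-BBN then NaOH/H2O2 would give the diol 2-(trimethylsilyl)ethyl 7α,12-dihydroxy-8,8-dimethoxy-13,14,15,16,17-pentanorlabdan-19-oate F6. PPTS in wet acetone would give the hydroxy ketone 2-(trimethylsilyl)ethyl 7α,12-dihydroxy-8-oxo-13,14,15,16,17-pentanorlabdan-19-oate F7. Wittig methylenation (Ph3PCH3Br, KOt-Bu, excess) then gives 22; steps 10 to 14 are replaced.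

3. Step 14. What may go wrong: oxidation at the C9 methine, over-oxidation to the enone, or low selectivity for the axial alcohol. The fallback sets out from 20 and comes back at 22. The C7 oxygen is introduced at the ketone stage by enolate chemistry. LiN(i-Pr)2 (2.2 equiv) then TBSOTf would give the bis-silyl compound (primary silyl ether and kinetic C7=C8 silyl enol ether) 2-(trimethylsilyl)ethyl 8,12-bis(tert-butyldimethylsilyloxy)-13,14,15,16,17-pentanorlabd-7-en-19-oate F8. Rubottom oxidation with dimethyldioxirane (attack on the α face, silyl shift) would give 2-(trimethylsilyl)ethyl 7α,12-bis(tert-butyldimethylsilyloxy)-8-oxo-13,14,15,16,17-pentanorlabdan-19-oate F9. Lombardo methylenation (Zn, CH2Br2, TiCl4) would give 2-(trimethylsilyl)ethyl 7α,12-bis(tert-butyldimethylsilyloxy)-13,14,15,16-tetranorlabd-8(17)-en-19-oate F10. HF·pyridine in THF then removes both silyl ethers and gives 22.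

**Further compounds**
F1 | step 8 | 2-(trimethylsilyl)ethyl 8,8-dimethoxy-2ξ-(phenylsulfonyl)-13,14,15,16,17,18-hexanorlabda-4,11-dien-19-oate | C=C[C@H]1C(OC)(OC)CCC2=C(C(=O)OCC[Si](C)(C)C)CC(S(=O)(=O)c3ccccc3)C[C@]12C
F2 | step 8 | 2-(trimethylsilyl)ethyl 8,8-dimethoxy-13,14,15,16,17-pentanorlabd-11-en-19-oate | C=C[C@H]1C(OC)(OC)CC[C@@H]2[C@]1(C)CCC[C@]2(C)C(=O)OCC[Si](C)(C)C
F3 | step 11 | 2-(trimethylsilyl)ethyl 8,8-dimethoxy-7-oxo-13,14,15,16,17-pentanorlabda-5,11-dien-19-oate | C=C[C@H]1C(OC)(OC)C(=O)C=C2[C@]1(C)CCC[C@]2(C)C(=O)OCC[Si](C)(C)C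
F4 | step 11 | 2-(trimethylsilyl)ethyl 8,8-dimethoxy-7-oxo-13,14,15,16,17-pentanorlabd-11-en-19-oate | C=C[C@H]1C(OC)(OC)C(=O)C[C@@H]2[C@]1(C)CCC[C@]2(C)C(=O)OCC[Si](C)(C)C
F5 | step 11 | 2-(trimethylsilyl)ethyl 7α-hydroxy-8,8-dimethoxy-13,14,15,16,17-pentanorlabd-11-en-19-oate | C=C[C@H]1C(OC)(OC)[C@H](O)C[C@@H]2[C@]1(C)CCC[C@]2(C)C(=O)OCC[Si](C)(C)C
F6 | step 11 | 2-(trimethylsilyl)ethyl 7α,12-dihydroxy-8,8-dimethoxy-13,14,15,16,17-pentanorlabdan-19-oate | OCC[C@H]1C(OC)(OC)[C@H](O)C[C@@H]2[C@]1(C)CCC[C@]2(C)C(=O)OCC[Si](C)(C)C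
F7 | step 11 | 2-(trimethylsilyl)ethyl 7α,12-dihydroxy-8-oxo-13,14,15,16,17-pentanorlabdan-19-oate | OCC[C@H]1C(=O)[C@H](O)C[C@@H]2[C@]1(C)CCC[C@]2(C)C(=O)OCC[Si](C)(C)C
F8 | step 14 | 2-(trimethylsilyl)ethyl 8,12-bis(tert-butyldimethylsilyloxy)-13,14,15,16,17-pentanorlabd-7-en-19-oate | CC(C)(C)[Si](C)(C)OCC[C@H]1C(O[Si](C)(C)C(C)(C)C)=CC[C@@H]2[C@]1(C)CCC[C@]2(C)C(=O)OCC[Si](C)(C)C
F9 | step 14 | 2-(trimethylsilyl)ethyl 7α,12-bis(tert-butyldimethylsilyloxy)-8-oxo-13,14,15,16,17-pentanorlabdan-19-oate | CC(C)(C)[Si](C)(C)OCC[C@H]1C(=O)[C@H](O[Si](C)(C)C(C)(C)C)C[C@@H]2[C@]1(C)CCC[C@]2(C)C(=O)OCC[Si](C)(C)C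
F10 | step 14 | 2-(trimethylsilyl)ethyl 7α,12-bis(tert-butyldimethylsilyloxy)-13,14,15,16-tetranorlabd-8(17)-en-19-oate | CC(C)(C)[Si](C)(C)OCC[C@H]1C(=C)[C@H](O[Si](C)(C)C(C)(C)C)C[C@@H]2[C@]1(C)CCC[C@]2(C)C(=O)OCC[Si](C)(C)C
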